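**Assumption:** the target SMILES has no stereocentres, and the 4,4'-axis is flanked only by H-3/H-5 (like 1,1'-binaphthyl), so it is not configurationally stable. The compound is treated as achiral and no stereocontrol is needed.

## Retrosynthetic overview

1. Target 10 ⇐ bis-benzyl ether 9 by debenzylation of the two 7-OH groups.
2. 9 ⇐ bis(aryl) hexa-2,4-diynedioate 8 by a double 6-endo-dig hydroarylation. Both pyranone rings are formed last, onto a C4–C4' bond that already exists (proposed new step).
3. 8 ⇐ aryl propiolate 7 by Glaser–Hay coupling, so the hindered 4,4'-bond is made as an unhindered sp–sp bond.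
4. 7 ⇐ phenol 5 + propiolic acid 6; 5 ⇐ syringol 1 by O-benzylation, Vilsmeier formylation and Dakin oxidation.

## Route

**Step 1**
Reactants: 1, 2,6-dimethoxyphenol (syringol); 2, benzyl bromide
Product: 3, 2-(benzyloxy)-1,3-dimethoxybenzene
Conditions: K2CO3, DMF, 60 °C
Reagents that add atoms: benzyl bromide (2), BrCc1ccccc1
Why: Williamson ether synthesis; the phenoxide is the only nucleophile and benzyl bromide is an unhindered SN2 electrophile.

**Step 2**
Reactants: 3, 2-(benzyloxy)-1,3-dimethoxybenzene
Product: 4, 3-(benzyloxy)-2,4-dimethoxybenzaldehyde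
Conditions: POCl3, DMF, 0 → 75 °C; then aq. NaOAc
Reagents that add atoms: DMF, CN(C)C=O (formyl carbon); water, O (carbonyl oxygen on iminium hydrolysis)
Why: Vilsmeier–Haack formylation; as with 1,2,3-trimethoxybenzene, attack occurs at C4 (ortho/para to the two coplanar OMe groups) and not para to the twisted central ether.

**Step 3**
Reactants: 4, 3-(benzyloxy)-2,4-dimethoxybenzaldehyde
Product: 5, 3-(benzyloxy)-2,4-dimethoxyphenol
Conditions: mCPBA, CH2Cl2, 0 °C → rt; then K2CO3, MeOH, rt
Reagents that add atoms: mCPBA, OOC(=O)c1cccc(Cl)c1 (inserted oxygen)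
Why: Baeyer–Villiger (Dakin-type) oxidation; the electron-rich o,p-alkoxy aryl group migrates in preference to H, and mild methanolysis of the aryl formate releases the phenol.

**Step 4**
Reactants: 5, 3-(benzyloxy)-2,4-dimethoxyphenol; 6, propiolic acid
Product: 7, 3-(benzyloxy)-2,4-dimethoxyphenyl prop-2-ynoate
Conditions: DCC, DMAP (5 mol%), CH2Cl2, −10 °C → rt
Reagents that add atoms: propiolic acid (6), C#CC(=O)O
Why: Steglich esterification, the standard route to aryl propiolates; low temperature and low DMAP loading suppress conjugate addition to the ynoate.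

**Step 5**
Reactants: 7, 3-(benzyloxy)-2,4-dimethoxyphenyl prop-2-ynoate (2 equiv)
Product: 8, bis[3-(benzyloxy)-2,4-dimethoxyphenyl] hexa-2,4-diynedioate
Conditions: CuCl (10 mol%), TMEDA (10 mol%), O2 (1 atm), acetone, rt
Reagents that add atoms: none
Why: Glaser–Hay oxidative homocoupling of a terminal propiolate ester, which is established for alkyl propiolates; it forms the future C4–C4' bond between two unhindered sp carbons.

**Step 6**
Reactants: 8, bis[3-(benzyloxy)-2,4-dimethoxyphenyl] hexa-2,4-diynedioate
Product: 9, 7,7'-bis(benzyloxy)-6,6',8,8'-tetramethoxy-2H,2'H-[4,4'-bichromene]-2,2'-dione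
Conditions: [JohnPhosAu(MeCN)]SbF6 (10 mol%), DCE/HFIP 9:1, 0.02 M, 50 °C
Reagents that add atoms: none
Why: Proposed new method: a twofold gold(I)-catalysed intramolecular 6-endo-dig hydroarylation of a conjugated 1,3-diyne bis(aryl ester), building both pyranone rings onto the existing C4–C4' bond. Cationic Au(I) π-activates one ynoate; the only free ortho carbon of the aryl ester (para to OBn, so strongly nucleophilic) attacks the β-alkyne carbon anti to gold; rearomatisation and HFIP-assisted protodeauration give a 4-alkynylcoumarin. This intermediate is an aryl 3-(hetero)arylpropiolate and cyclises the same way. The tether fixes the regiochemistry on both the arene and the diyne, and the isomerisation is atom-neutral. The closest known reaction type is the Au-, Pd- or Pt-catalysed intramolecular hydroarylation of aryl alkynoates (including aryl 3-arylpropiolates) to coumarins, which has not been shown on diynedioates to give 4,4'-bicoumarins.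

**Step 7**
Reactants: 9, 7,7'-bis(benzyloxy)-6,6',8,8'-tetramethoxy-2H,2'H-[4,4'-bichromene]-2,2'-dione
Product: 10, 7,7'-dihydroxy-6,6',8,8'-tetramethoxy-2H,2'H-[4,4'-bichromene]-2,2'-dione
Conditions: BCl3, pentamethylbenzene, CH2Cl2, −78 °C; MeOH quench
Reagents that add atoms: none
Why: Lewis-acid debenzylation with a non-Lewis-basic cation scavenger; at −78 °C aryl benzyl ethers cleave while aryl methyl ethers, the lactones and the C3=C4 bonds are untouched (the last of these is why hydrogenolysis is avoided).

## Compound list

1 | 2,6-dimethoxyphenol (syringol) | COc1cccc(OC)c1O | starting material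
2 | benzyl bromide | BrCc1ccccc1 | starting material
3 | 2-(benzyloxy)-1,3-dimethoxybenzene | COc1cccc(OC)c1OCc1ccccc1 | intermediate
4 | 3-(benzyloxy)-2,4-dimethoxybenzaldehyde | COc1ccc(C=O)c(OC)c1OCc1ccccc1 | intermediate
5 | 3-(benzyloxy)-2,4-dimethoxyphenol | COc1ccc(O)c(OC)c1OCc1ccccc1 | intermediate
6 | propiolic acid | C#CC(=O)O | starting material
7 | 3-(benzyloxy)-2,4-dimethoxyphenyl prop-2-ynoate | COc1ccc(OC(=O)C#C)c(OC)c1OCc1ccccc1 | intermediate
8 | bis[3-(benzyloxy)-2,4-dimethoxyphenyl] hexa-2,4-diynedioate | COc1ccc(OC(=O)C#CC#CC(=O)Oc2ccc(OC)c(OCc3ccccc3)c2OC)c(OC)c1OCc1ccccc1 | intermediate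
9 | 7,7'-bis(benzyloxy)-6,6',8,8'-tetramethoxy-2H,2'H-[4,4'-bichromene]-2,2'-dione | COc1cc2c(-c3cc(=O)oc4c(OC)c(OCc5ccccc5)c(OC)cc34)cc(=O)oc2c(OC)c1OCc1ccccc1 | intermediate
10 | 7,7'-dihydroxy-6,6',8,8'-tetramethoxy-2H,2'H-[4,4'-bichromene]-2,2'-dione | COc1cc2c(-c3cc(=O)oc4c(OC)c(O)c(OC)cc34)cc(=O)oc2c(OC)c1O | target

## Summary

Total step count: 7
Longest linear sequence: 7 steps (1 → 3 → 4 → 5 → 7 → 8 → 9 → 10)

Three steps most likely to fail:

1. **Step 6 (proposed new double hydroarylation).** Risks are ipso attack at the ester-bearing carbon (activated by the para-OMe), stalling after the first ring closure, and gold-induced decomposition of the electron-poor diyne. Fallback, known chemistry: abandon the diyne and form the C4–C4' bond by reductive homocoupling. Condense phenol 5 with Meldrum's acid and cyclise (Eaton's reagent) to 7-(benzyloxy)-4-hydroxy-6,8-dimethoxycoumarin, re-benzylating if the ether is lost. Convert it to the 4-triflate (Tf2O, Et3N) and dimerise with Ni(0) (NiCl2(PPh3)2, Zn, Et4NI, THF, 60 °C) to give 9, then run step 7.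

2. **Step 5 (Glaser–Hay coupling on an aryl propiolate).** The activated aryl ester may suffer amine-initiated conjugate addition or oligomerisation. Fallback: bring the diyne in ready-made. Oxidise commercial hexa-2,4-diyne-1,6-diol (Jones) to hexa-2,4-diynedioic acid and esterify it twice with phenol 5 (DIC, cat. DMAP, 0 °C) to reach 8 without forming a C–C bond on the labile ester.

3. **Step 4 (propiolate esterification of a hindered, electron-rich phenol).** Phenol or DMAP Michael addition to the ynoate and N-acylurea formation can erode the yield. Fallback: acylate 5 with 3-(trimethylsilyl)propioloyl chloride (pyridine, CH2Cl2). Take the C-silyl ynoate directly to 8 by copper-mediated desilylative oxidative homocoupling (CuCl, DMF, air), which replaces both the carbodiimide coupling and the free terminal ynoate.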